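## The problem

The target is a flavone. Ring A carries a free hydroxyl at C5 and methoxy groups at C6 and C7. Ring B is joined to C2 of the pyrone ring C through C1' and carries oxygen on C2', C3', C4' and C6', with only C5' unsubstituted. There is no stereocentre, so nothing needs to steer configuration and the difficulty is entirely regiochemical. Seven oxygens sit on the two benzene rings, and the two phenols (O5 and O6') must be told apart from neighbours of nearly equal reactivity, above all O6' from O2' on the other side of C1'. The C2–C1' bond lies between two ortho oxygens, so a late union of a finished ring B with ring C would be a hindered coupling. The γ-pyrone opens when hard nucleophiles add at C2, its C4 carbonyl is open to organometallics, and methyl ethers next to a chelating site can be lost to excess Lewis acid. O5 is the easy oxygen, because it is peri to the C4 carbonyl and its methyl ether can be removed by chelation while the others stay. The enabling feature is the pattern on ring B: O2' and O6' are meta to each other with C1' between them, and C3' and C4' are oxygenated too. This is what forms when a four-carbon dimethoxy vinylketene joins a silyl ynol ether attached to C2, with O2' arising as a free phenol from the ketene carbonyl and O6' as a silyl ether from the alkyne.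

## Retrosynthesis

Target 22 is first simplified at its two phenols. O6' is returned to a silyl ether (21), O5 to a methyl ether (20), and the methyl group on O2' is removed (19). No carbon–carbon bond is touched, but each oxygen now has its own handle: O5 by chelation to C4=O, O6' by silicon, and O2' as the only free hydroxyl of 19. Carrying a free 5-hydroxyl through the route was set aside because the organolithium chemistry needed earlier would not tolerate it. The forward steps must methylate a hindered phenol without loosening the aryl silyl ether, and then remove one methyl group out of six.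

Ring B of 19 is then taken apart completely. Cutting C1'–C2', C2'–C3' and C5'–C6' gives a four-carbon piece (C2' to C5' with three oxygens), cyclobutenone 14, and a two-carbon piece (C1' and C6' with its oxygen), silyl ynol ether 8. The neighbouring cut at C2–C1' would require a coupling between two ortho oxygens and a ready-made pentasubstituted arene with O6' already marked. Pairing the fragments the other way, through a 2,3-dimethoxycyclobutenone, would put the free phenol on C6' and the silyl ether on C2', which is wrong for the methylation that follows. The chosen cut removes a ring and five substituents at once: 8 holds only rings A and C, and 14 has six carbons. The forward reaction must join ketene and alkyne in one orientation, leave the pyrone alone, and run below the temperature at which 8 rearranges.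

Cyclobutenone 14 is cut across C1–C2 and C3–C4 into methoxyketene 13, generated from methoxyacetyl chloride 12, and methoxyethyne 11. A ketene acetal route with later loss of methanol uses only catalogue reagents, but the elimination can run toward either α-carbon, and the wrong direction gives the 2,3-dimethoxy isomer that swaps the roles of O2' and O6'. With 11 the double bond is in place from the start, and the orientation of the cycloaddition puts the two methoxy-bearing carbons side by side. The price is a volatile alkyne, made from chloroacetal 9 by elimination.

In 8 the C≡C–O unit is cut back to the ester of 5. The oxygen-bound alkyne carbon is the former ester carbonyl carbon, and the carbon bound to C2 is a one-carbon unit inserted between them. This homologation through ynolate 7 reaches the ynol ether in one operation, whereas oxygenating a terminal acetylide would first need a 2-ethynylchromone several steps beyond 5. The forward step asks that a carbenoid and an alkyllithium react at the side chain faster than at the pyrone.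

Ester 5 is opened at O1–C2 and C2–C3 to o-hydroxyacetophenone 2 and diethyl oxalate 3, by way of diketo ester 4, so that the pyrone and its C2 carboxyl arrive together. Ketone 2 is cut at the aryl–acyl bond (C4a–C4) to 3,4,5-trimethoxyphenol 1. Its two ortho positions are equivalent and its para position is blocked, so the acylation has one place to go.

## Roads not taken

Alternative 1: Ring C would be cut at C2–C3 and C3–C4, removing C3 and leading back to 3-silyloxybenzofuran A1. In the forward step dibromocarbene from CHBr3 and KOtBu adds to the enol ether double bond of A1, and the cyclopropane opens with loss of bromide and silyl to give 3-bromoflavone A2.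
- Merits: every intermediate is robust, and no organolithium reagent meets a chromone.
- Weak points: A1 needs ring B complete, with O6' already protected, on the hindered C2 of a benzofuranone, so the central problem moves into the starting material. The carbene must also add to a tetrasubstituted enol ether shielded by a 2,6-disubstituted aryl group while several electron-rich rings compete. The bromine of A2 has no place in the target, so a reduction is added to debenzylation and 5-O-demethylation.
- Comparison: this road is safer in handling. Against that, the chosen plan needs no preformed ring B, carries no atom that must later be removed, and distinguishes O2' from O6' through the mechanism.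

Alternative 2: Ring A would be cut at C5–C6, leading back to pyranone keto ester A3. In the forward step NaOMe in methanol forms the enolate at the methoxy-bearing side-chain carbon, which attacks the ester carbonyl and closes ring A, and the ring aromatises to 5,7-diol A4.
- Merits: O5 arrives as a free, chelated hydroxyl, so no demethylation is needed. The 7-hydroxyl of A4 should methylate selectively because the 5-hydroxyl is hydrogen-bonded.
- Weak points: A3 is a pyranone with three different carbon substituents, one of them the finished ring B, and is itself a multistep target. Methoxide can open the pyranone or cleave the β-dicarbonyl chain. The more acidic methylene between pyranone and ketone gives the dominant, unproductive enolate. Two further steps follow A4.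
- Comparison: this road is better at O5. The chosen plan answers with a chelation-controlled demethylation, one of the most dependable operations in flavone chemistry, and with much shorter access to its key-step partners.

Alternative 3: Ring C would be cut at C4a–C4, C4–C3 and O1–C2 into iodophenol A5, carbon monoxide and arylalkyne A6. In the forward step PdCl2(PPh3)2, CO and Et2NH give flavone A7 by carbonylative coupling and conjugate ring closure.
- Merits: this is the most convergent road. A5 and A6 can both be drawn from phenol 1 (one and three steps), and one Lewis acid treatment of A7 could remove the benzyl and 5-methyl groups together. It would be about six steps against nine, with better-known reactions, and in step count it is the better route.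
- Weak points: oxidative addition to zerovalent palladium is slow for an electron-rich aryl iodide with two ortho substituents, and the alkyne is also flanked twice. Coupling without CO uptake would lead to a benzofuran. The ynone can close in the five-membered sense to an aurone instead of the flavone.
- Comparison: the chosen plan is longer. Against that, it uses no transition metal or CO, its ring closure cannot give an aurone, and ring B is built de novo, so it does not depend on both rings mapping onto phenol 1. The crowding around C2–C1' is also built up after the C2–carbon bond exists.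

Key step: step 6

Remark on the chemistry: cyclobutenone 14 is made and used as the racemate, and its one stereocentre disappears when ring B becomes aromatic. Methoxyethyne 11 is not assumed to be a stock chemical and is prepared in step 4.

Step 1
Reactants: 1 3,4,5-trimethoxyphenol
Product: 2 1-(6-hydroxy-2,3,4-trimethoxyphenyl)ethan-1-one
Conditions: AcOH, BF3·OEt2 (as medium), 90 °C; H2O
Reagents that add atoms: acetic acid, CC(=O)O
Why: Friedel–Crafts (Nencki-type) C-acetylation through O-acetylation and BF3-driven Fries-type migration; both ortho positions are equivalent and the para position is blocked, so a single ketone should form.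

Step 2
Reactants: 2 1-(6-hydroxy-2,3,4-trimethoxyphenyl)ethan-1-one; 3 diethyl oxalate
Product: 5 ethyl 5,6,7-trimethoxy-4-oxo-4H-chromene-2-carboxylate, via diketo ester 4 (not isolated)
Conditions: NaOEt, EtOH, 78 °C; then HCl, EtOH, 78 °C
Reagents that add atoms: none
Why: Crossed Claisen condensation of the methyl ketone enolate with the non-enolisable oxalate gives 4; acid then closes the pyrone by attack of the phenol on the C2 ketone and loss of water, the standard chromone-2-carboxylate synthesis.

Step 3
Reactants: 5 ethyl 5,6,7-trimethoxy-4-oxo-4H-chromene-2-carboxylate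
Product: 8 5,6,7-trimethoxy-2-{[(triisopropylsilyl)oxy]ethynyl}-4H-chromen-4-one, via dibromomethyl ketone 6 (not isolated), via lithium ynolate 7 (not isolated)
Conditions: CH2Br2, lithium 2,2,6,6-tetramethylpiperidide, THF, −78 °C; LiN(SiMe3)2; n-BuLi, −78 → −20 °C; iPr3SiOTf (2.2 equiv), −78 → 0 °C
Reagents that add atoms: dibromomethane, BrCBr; triisopropylsilyl trifluoromethanesulfonate, CC(C)[Si](OS(=O)(=O)C(F)(F)F)(C(C)C)C(C)C
Why: Kowalski ester homologation stopped at the ynolate: LiCHBr2 adds to the ester carbonyl (the most electrophilic site), ketone 6 is enolised, and bromine–lithium exchange triggers a carbenoid 1,2-shift of the chromonyl group to ynolate 7. The bulky silyl triflate then traps 7 on oxygen; low temperature and fast halogen exchange should keep the alkyllithium away from the pyrone.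

Step 4
Reactants: 9 2-chloro-1,1-dimethoxyethane
Product: 11 methoxyethyne, via sodium methoxyethynide 10 (not isolated)
Conditions: NaNH2 (3 equiv), liquid NH3, −33 °C; then saturated aqueous NaCl, −70 °C, distilled into a cold trap
Reagents that add atoms: none
Why: Successive base-induced eliminations of methanol and HCl give acetylide 10, which is protonated on work-up; this is the classical preparation of alkoxyacetylenes from chloroacetals.

Step 5
Reactants: 11 methoxyethyne; 12 methoxyacetyl chloride
Product: 14 3,4-dimethoxycyclobut-2-en-1-one (racemic), via methoxyketene 13 (not isolated)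
Conditions: Et3N (slow addition), Et2O, 0 °C → rt, excess 11
Reagents that add atoms: none
Why: Dehydrochlorination gives ketene 13, which is trapped in a (2+2) ketene–alkoxyalkyne cycloaddition; the nucleophilic CH carbon of 11 bonds to the ketene carbonyl carbon, so the two methoxy-bearing carbons end up adjacent at C3 and C4. C4 forms as a racemic centre that is destroyed in step 6.

Step 6
Reactants: 8 5,6,7-trimethoxy-2-{[(triisopropylsilyl)oxy]ethynyl}-4H-chromen-4-one; 14 3,4-dimethoxycyclobut-2-en-1-one (racemic)
Product: 19 2-{2-hydroxy-3,4-dimethoxy-6-[(triisopropylsilyl)oxy]phenyl}-5,6,7-trimethoxy-4H-chromen-4-one, via vinylketene 15 (not isolated), via vinylcyclobutenone 16 (not isolated), via dienylketene 17 (not isolated), via cyclohexadienone 18 (not isolated)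
Conditions: toluene, 80 → 110 °C, 14 in slight excess
Reagents that add atoms: none
Why: The closest known reaction type is the Danheiser benzannulation of a cyclobutenone with a siloxyalkyne. Heating opens 14 by conrotatory 4π electrocyclic ring opening, the C4 methoxy group turning outward, to vinylketene 15. The ketene C=C of 15 adds across the alkyne of 8 in a (2+2) cycloaddition, the carbonyl carbon bonding to the chromone-bearing alkyne carbon (C1'–C2') and the α-carbon to the silyloxy carbon (C5'–C6'), to give 16. A second 4π opening gives dienylketene 17, and thermal disrotatory 6π electrocyclisation between the ketene carbon and the terminal methoxyvinyl carbon closes six-membered ring B (C2'–C3'); only the isomer of 17 with the vinyl group turned inward can close, and reversible opening of 16 supplies it. Tautomerisation of dienone 18 gives the phenol. No stereocentre remains, since C4 of 14 and the sp3 carbons of 16 and 18 all become aromatic. The step needs one orientation of the ketene–alkyne union and reaction at the alkyne in preference to the pyrone C2=C3 bond; the first is fixed by the oxygen lone pair of the ynol ether, which makes the chromone-bearing carbon the nucleophilic terminus, and the second by the far higher ketenophilicity of an ynol ether than of a trisubstituted enone. The silyl group stays on O6', so O2' alone appears as a free phenol.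

Step 7
Reactants: 19 2-{2-hydroxy-3,4-dimethoxy-6-[(triisopropylsilyl)oxy]phenyl}-5,6,7-trimethoxy-4H-chromen-4-one
Product: 20 5,6,7-trimethoxy-2-{2,3,4-trimethoxy-6-[(triisopropylsilyl)oxy]phenyl}-4H-chromen-4-one
Conditions: MeI, K2CO3, acetone, 40 °C
Reagents that add atoms: iodomethane, CI
Why: Williamson O-methylation of the only free hydroxyl; anhydrous carbonate in acetone should leave the hindered aryl triisopropylsilyl ether in place.

Step 8
Reactants: 20 5,6,7-trimethoxy-2-{2,3,4-trimethoxy-6-[(triisopropylsilyl)oxy]phenyl}-4H-chromen-4-one
Product: 21 5-hydroxy-6,7-dimethoxy-2-{2,3,4-trimethoxy-6-[(triisopropylsilyl)oxy]phenyl}-4H-chromen-4-one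
Conditions: BCl3, CH2Cl2, −78 → 0 °C; H2O
Reagents that add atoms: none
Why: Chelation-controlled Lewis acid dealkylation: boron binds between the C4 carbonyl and O5, and chloride removes that peri methyl group as chloromethane, while the other five methyl ethers have no such chelate at low temperature. Partial loss of the silyl group would be harmless because step 9 removes it.

Step 9
Reactants: 21 5-hydroxy-6,7-dimethoxy-2-{2,3,4-trimethoxy-6-[(triisopropylsilyl)oxy]phenyl}-4H-chromen-4-one
Product: 22 5,6'-dihydroxy-6,7,2',3',4'-pentamethoxyflavone [5-hydroxy-2-(6-hydroxy-2,3,4-trimethoxyphenyl)-6,7-dimethoxy-4H-chromen-4-one]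
Conditions: Bu4NF, AcOH, THF, 0 °C
Reagents that add atoms: none
Why: Fluoride desilylation driven by the strength of the Si–F bond; acetic acid buffers the phenoxide so the pyrone is not exposed to a basic medium.

Compound list

1 | 3,4,5-trimethoxyphenol | COc1cc(O)cc(OC)c1OC | starting material
2 | 1-(6-hydroxy-2,3,4-trimethoxyphenyl)ethan-1-one | CC(=O)c1c(O)cc(OC)c(OC)c1OC | intermediate
3 | diethyl oxalate | CCOC(=O)C(=O)OCC | starting material
4 | ethyl 4-(6-hydroxy-2,3,4-trimethoxyphenyl)-2,4-dioxobutanoate | CCOC(=O)C(=O)CC(=O)c1c(O)cc(OC)c(OC)c1OC | intermediate
5 | ethyl 5,6,7-trimethoxy-4-oxo-4H-chromene-2-carboxylate | CCOC(=O)c1cc(=O)c2c(OC)c(OC)c(OC)cc2o1 | intermediate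
6 | 2-(2,2-dibromoacetyl)-5,6,7-trimethoxy-4H-chromen-4-one (present as its lithium enolate) | O=C(C(Br)Br)c1cc(=O)c2c(OC)c(OC)c(OC)cc2o1 | intermediate
7 | lithium 2-(5,6,7-trimethoxy-4-oxo-4H-chromen-2-yl)ethyn-1-olate | [Li+].[O-]C#Cc1cc(=O)c2c(OC)c(OC)c(OC)cc2o1 | intermediate
8 | 5,6,7-trimethoxy-2-{[(triisopropylsilyl)oxy]ethynyl}-4H-chromen-4-one | COc1cc2oc(C#CO[Si](C(C)C)(C(C)C)C(C)C)cc(=O)c2c(OC)c1OC | intermediate
9 | 2-chloro-1,1-dimethoxyethane | COC(CCl)OC | starting material
10 | sodium methoxyethynide | [Na+].[C-]#COC | intermediate
11 | methoxyethyne | COC#C | intermediate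
12 | methoxyacetyl chloride | COCC(Cl)=O | starting material
13 | methoxyketene (2-methoxyethen-1-one) | COC=C=O | intermediate
14 | 3,4-dimethoxycyclobut-2-en-1-one (racemic) | COC1=CC(=O)C1OC | intermediate
15 | (Z)-3,4-dimethoxybuta-1,3-dien-1-one | O=C=C/C(OC)=C/OC | intermediate
16 | 4-[(Z)-1,2-dimethoxyethenyl]-2-(5,6,7-trimethoxy-4-oxo-4H-chromen-2-yl)-3-[(triisopropylsilyl)oxy]cyclobut-2-en-1-one (racemic) | CO/C=C(\OC)C1C(=O)C(c2cc(=O)c3c(OC)c(OC)c(OC)cc3o2)=C1O[Si](C(C)C)(C(C)C)C(C)C | intermediate
17 | (3E,5Z)-5,6-dimethoxy-2-(5,6,7-trimethoxy-4-oxo-4H-chromen-2-yl)-3-[(triisopropylsilyl)oxy]hexa-1,3,5-trien-1-one | O=C=C(c1cc(=O)c2c(OC)c(OC)c(OC)cc2o1)/C(O[Si](C(C)C)(C(C)C)C(C)C)=C\C(OC)=C\OC | intermediate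
18 | 5,6-dimethoxy-2-(5,6,7-trimethoxy-4-oxo-4H-chromen-2-yl)-3-[(triisopropylsilyl)oxy]cyclohexa-2,4-dien-1-one (racemic) | COC1C(=O)C(c2cc(=O)c3c(OC)c(OC)c(OC)cc3o2)=C(O[Si](C(C)C)(C(C)C)C(C)C)C=C1OC | intermediate
19 | 2-{2-hydroxy-3,4-dimethoxy-6-[(triisopropylsilyl)oxy]phenyl}-5,6,7-trimethoxy-4H-chromen-4-one | COc1cc2oc(-c3c(O)c(OC)c(OC)cc3O[Si](C(C)C)(C(C)C)C(C)C)cc(=O)c2c(OC)c1OC | intermediate
20 | 5,6,7-trimethoxy-2-{2,3,4-trimethoxy-6-[(triisopropylsilyl)oxy]phenyl}-4H-chromen-4-one | COc1cc2oc(-c3c(OC)c(OC)c(OC)cc3O[Si](C(C)C)(C(C)C)C(C)C)cc(=O)c2c(OC)c1OC | intermediate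
21 | 5-hydroxy-6,7-dimethoxy-2-{2,3,4-trimethoxy-6-[(triisopropylsilyl)oxy]phenyl}-4H-chromen-4-one | COc1cc2oc(-c3c(OC)c(OC)c(OC)cc3O[Si](C(C)C)(C(C)C)C(C)C)cc(=O)c2c(O)c1OC | intermediate
22 | 5,6'-dihydroxy-6,7,2',3',4'-pentamethoxyflavone | COc1cc(O)c(-c2cc(=O)c3c(O)c(OC)c(OC)cc3o2)c(OC)c1OC | target

Total step count: 9. Longest linear sequence: 7 steps (steps 1, 2, 3, 6, 7, 8 and 9, from 1 to 22); steps 4 and 5 form the two-step branch to 14.

Least certain steps

Step 6 (key step). The alkyne carbon that must attack the ketene is attached to the electron-poor pyrone, so the cycloaddition may be slow. Vinylketene 15 would then be lost to dimerisation, to addition at the pyrone C2=C3 bond or to acylation of the product phenol. The vinylogous ester character of 14 may also call for temperatures at which silicon in 8 begins to shift from oxygen to carbon. The fallback drops the annulation and uses the fact that ring B, like ring A, maps onto phenol 1. It sets out from 1 and 2 and comes back at 22. Ortho-formylation of 1 (MgCl2, Et3N, paraformaldehyde) would give 6-hydroxy-2,3,4-trimethoxybenzaldehyde F1. Benzylation (BnBr, K2CO3) would give 6-(benzyloxy)-2,3,4-trimethoxybenzaldehyde F2. Claisen–Schmidt condensation of F2 with 2 (KOH, EtOH) would give (E)-3-[6-(benzyloxy)-2,3,4-trimethoxyphenyl]-1-(6-hydroxy-2,3,4-trimethoxyphenyl)prop-2-en-1-one F3. Oxidative cyclisation with catalytic I2 in DMSO would give 2-[6-(benzyloxy)-2,3,4-trimethoxyphenyl]-5,6,7-trimethoxy-4H-chromen-4-one F4. BCl3 would then remove the benzyl group and the chelated 5-methyl group together to reach 22.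

Step 3. Dibromomethyllithium or butyllithium may add to the C4 carbonyl or at C2 of the pyrone with ring opening, instead of reacting at the ester and the dibromo enolate. The ynolate may also be silylated on carbon. The fallback sets out from 5 and comes back at 8 without a carbenoid or alkyllithium meeting the chromone. NaBH4 reduction of the activated ester would give 2-(hydroxymethyl)-5,6,7-trimethoxy-4H-chromen-4-one F5. MnO2 oxidation would give 5,6,7-trimethoxy-4-oxo-4H-chromene-2-carbaldehyde F6. Ohira–Bestmann homologation would give 2-ethynyl-5,6,7-trimethoxy-4H-chromen-4-one F7. Deprotonation of F7 with LiN(SiMe3)2, oxygenation of the acetylide with LiOOtBu to ynolate 7 and trapping with iPr3SiOTf would give 8.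

Step 5. Methoxyketene may dimerise or polymerise faster than it is trapped by the volatile alkyne, and hydrogen chloride from the ammonium salt may add to the ynol ether. The fallback sets out from 12 and comes back at 14, using 1,1-dimethoxyethene as the ketenophile. The (2+2) cycloaddition would give 2,3,3-trimethoxycyclobutan-1-one F8, and base-induced loss of methanol (Et3N or basic alumina) would give 14. The elimination must be steered toward the CH2 carbon and its direction proven, which is why this is the reserve and not the first choice.

Step 8. A second methyl ether may be cleaved (at C6 next to the boron-bound O5, or on ring B) if the Lewis acid is in excess or the mixture warms. The fallback sets out from 20 and comes back at 22 with the order of events reversed. Fluoride desilylation first would give 2-(6-hydroxy-2,3,4-trimethoxyphenyl)-5,6,7-trimethoxy-4H-chromen-4-one F9. The peri methyl group would then be removed with the milder chelating reagent MgI2 in ether–toluene, where iodide is the dealkylating nucleophile and selectivity is judged on the final compound.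

Further compounds

F1 | step 6 | 6-hydroxy-2,3,4-trimethoxybenzaldehyde | COc1cc(O)c(C=O)c(OC)c1OC
F2 | step 6 | 6-(benzyloxy)-2,3,4-trimethoxybenzaldehyde | COc1cc(OCc2ccccc2)c(C=O)c(OC)c1OC
F3 | step 6 | (E)-3-[6-(benzyloxy)-2,3,4-trimethoxyphenyl]-1-(6-hydroxy-2,3,4-trimethoxyphenyl)prop-2-en-1-one | COc1cc(O)c(C(=O)/C=C/c2c(OCc3ccccc3)cc(OC)c(OC)c2OC)c(OC)c1OC
F4 | step 6 | 2-[6-(benzyloxy)-2,3,4-trimethoxyphenyl]-5,6,7-trimethoxy-4H-chromen-4-one | COc1cc(OCc2ccccc2)c(-c2cc(=O)c3c(OC)c(OC)c(OC)cc3o2)c(OC)c1OC
F5 | step 3 | 2-(hydroxymethyl)-5,6,7-trimethoxy-4H-chromen-4-one | COc1cc2oc(CO)cc(=O)c2c(OC)c1OC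
F6 | step 3 | 5,6,7-trimethoxy-4-oxo-4H-chromene-2-carbaldehyde | COc1cc2oc(C=O)cc(=O)c2c(OC)c1OC
F7 | step 3 | 2-ethynyl-5,6,7-trimethoxy-4H-chromen-4-one | COc1cc2oc(C#C)cc(=O)c2c(OC)c1OC
F8 | step 5 | 2,3,3-trimethoxycyclobutan-1-one (racemic) | COC1C(=O)CC1(OC)OC
F9 | step 8 | 2-(6-hydroxy-2,3,4-trimethoxyphenyl)-5,6,7-trimethoxy-4H-chromen-4-one | COc1cc(O)c(-c2cc(=O)c3c(OC)c(OC)c(OC)cc3o2)c(OC)c1OC
A1 | alternative 1 | tert-butyl({2-[6-(benzyloxy)-2,3,4-trimethoxyphenyl]-4,5,6-trimethoxy-1-benzofuran-3-yl}oxy)dimethylsilane | COc1cc2oc(-c3c(OCc4ccccc4)cc(OC)c(OC)c3OC)c(O[Si](C)(C)C(C)(C)C)c2c(OC)c1OC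
A2 | alternative 1 | 2-[6-(benzyloxy)-2,3,4-trimethoxyphenyl]-3-bromo-5,6,7-trimethoxy-4H-chromen-4-one | COc1cc(OCc2ccccc2)c(-c2oc3cc(OC)c(OC)c(OC)c3c(=O)c2Br)c(OC)c1OC
A3 | alternative 2 | methyl 6-[6-(benzyloxy)-2,3,4-trimethoxyphenyl]-2-(3-methoxy-2-oxopropyl)-4-oxo-4H-pyran-3-carboxylate | COCC(=O)Cc1oc(-c2c(OCc3ccccc3)cc(OC)c(OC)c2OC)cc(=O)c1C(=O)OC
A4 | alternative 2 | 2-[6-(benzyloxy)-2,3,4-trimethoxyphenyl]-5,7-dihydroxy-6-methoxy-4H-chromen-4-one | COc1cc(OCc2ccccc2)c(-c2cc(=O)c3c(O)c(OC)c(O)cc3o2)c(OC)c1OC
A5 | alternative 3 | 2-iodo-3,4,5-trimethoxyphenol | COc1cc(O)c(I)c(OC)c1OC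
A6 | alternative 3 | 1-(benzyloxy)-2-ethynyl-3,4,5-trimethoxybenzene | COc1cc(OCc2ccccc2)c(C#C)c(OC)c1OC
A7 | alternative 3 | 2-[6-(benzyloxy)-2,3,4-trimethoxyphenyl]-5,6,7-trimethoxy-4H-chromen-4-one | COc1cc(OCc2ccccc2)c(-c2cc(=O)c3c(OC)c(OC)c(OC)cc3o2)c(OC)c1OC
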